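**Assumptions:** The target is taken exactly as drawn, i.e. (1R,3aR,4R,5S,7aS)-3-ethyl-1,4,5,7-tetramethyl-5-[(1E,3E)-4-phenylbuta-1,3-dienyl]-3a,4,5,7a-tetrahydro-1H-indene-4-carboxylic acid. Numbered compounds are substrates, intermediates and the building blocks that supply skeletal carbons; simple reagents (TBSCl, I2, NaClO2) are given by name and SMILES in the step. The route is a design, not a tested procedure.

## Retrosynthetic overview

1. Acid **18** comes from Pinnick oxidation of aldehyde **17**, which comes from an intramolecular Diels–Alder reaction (IMDA) of the acyclic (2E,4Z,6S,7E,9E,11E,13E)-hexaenal **16**. Both rings form in this single step (bonds C3–C7 and C2–C10), and four stereocentres are set relative to C6.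
2. **16** comes from dienol **15**, made by Negishi carboalumination of propargyl alcohol and cross-coupling with (Z)-vinyl iodide **12**.
3. **12** comes from Stork–Zhao iodo-olefination of α-methyl aldehyde **10**.
4. **10** comes from the Roche aldehyde **3** by two formyl-ylide Wittig reactions and a cinnamylphosphonate HWE.
5. The only stereocentre carried in (C6 of the chain, C1 of the target) comes from (R)-Roche ester **1**.

## Route

**Step 1**
Reactants: **1** methyl (R)-3-hydroxy-2-methylpropanoate
Product: **2** methyl (R)-3-(tert-butyldimethylsilyloxy)-2-methylpropanoate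
Conditions: TBSCl, imidazole, DMF, 0 °C to rt
Reagents that add atoms: TBSCl, CC(C)(C)[Si](C)(C)Cl
Why: Standard silylation of the primary alcohol; the stereocentre is untouched.

**Step 2**
Reactants: **2**
Product: **3** (R)-3-(tert-butyldimethylsilyloxy)-2-methylpropanal
Conditions: DIBAL-H (1.05 equiv), CH2Cl2, −78 °C; MeOH then Rochelle salt; use crude
Reagents that add atoms: none
Why: Partial ester reduction; the aluminium hemiacetal is stable at −78 °C and collapses on work-up, and the α-stereocentre survives if the aldehyde is not chromatographed.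

**Step 3**
Reactants: **3**; **4** 2-(triphenylphosphoranylidene)propanal
Product: **5** (S,E)-5-(tert-butyldimethylsilyloxy)-2,4-dimethylpent-2-enal
Conditions: PhMe, 90 °C
Reagents that add atoms: **4**, CC(C=O)=P(c1ccccc1)(c1ccccc1)c1ccccc1
Why: Wittig reaction with a stabilised, non-basic ylide gives the (E)-trisubstituted enal without epimerising the α-centre (the descriptor changes from R to S only through CIP priorities).

**Step 4**
Reactants: **5**; **4**
Product: **6** (S,2E,4E)-7-(tert-butyldimethylsilyloxy)-2,4,6-trimethylhepta-2,4-dienal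
Conditions: PhMe, 110 °C
Reagents that add atoms: **4**, CC(C=O)=P(c1ccccc1)(c1ccccc1)c1ccccc1
Why: A second iterative E-selective Wittig homologation; the product dienal is less electrophilic than **5**, so over-homologation is slow.

**Step 5**
Reactants: **6**; **7** diethyl [(E)-3-phenylprop-2-enyl]phosphonate (diethyl cinnamylphosphonate)
Product: **8** tert-butyldimethyl{[(2S,3E,5E,7E,9E)-2,4,6-trimethyl-10-phenyldeca-3,5,7,9-tetraenyl]oxy}silane
Conditions: **7**, LiHMDS, THF, −78 °C; then **6**, −78 to 0 °C
Reagents that add atoms: **7**, CCOP(=O)(OCC)C/C=C/c1ccccc1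
Why: Horner–Wadsworth–Emmons reaction of an allylic phosphonate anion gives the new disubstituted alkene E-selectively; fast carbonyl addition at −78 °C avoids vinylogous deprotonation.

**Step 6**
Reactants: **8**
Product: **9** (2S,3E,5E,7E,9E)-2,4,6-trimethyl-10-phenyldeca-3,5,7,9-tetraen-1-ol
Conditions: TBAF, THF, 0 °C to rt
Reagents that add atoms: none
Why: Fluoride desilylation; the polyene is inert to these conditions.

**Step 7**
Reactants: **9**
Product: **10** (2S,3E,5E,7E,9E)-2,4,6-trimethyl-10-phenyldeca-3,5,7,9-tetraenal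
Conditions: Dess–Martin periodinane, NaHCO3, CH2Cl2, 0 °C; cold work-up, use at once
Reagents that add atoms: none
Why: Buffered, neutral Dess–Martin oxidation minimises epimerisation and conjugation of the α-methyl-β,γ-unsaturated aldehyde.

**Step 8**
Reactants: **10**; **11** propyltriphenylphosphonium bromide
Product: **12** [(1E,3E,5E,7E,9S,10Z)-11-iodo-5,7,9-trimethyltrideca-1,3,5,7,10-pentaenyl]benzene
Conditions: **11**, n-BuLi, THF; I2, −78 °C; NaHMDS, −20 °C; then **10**, −78 to −20 °C
Reagents that add atoms: **11**, CCC[P+](c1ccccc1)(c1ccccc1)c1ccccc1.[Br-]; iodine, II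
Why: Stork–Zhao olefination with the α-iodo ylide Ph3P=C(I)Et gives the (Z)-iodoalkene (iodine cis to the chain) under kinetic control, and carbonyl addition at −78 °C outruns enolisation.

**Step 9**
Reactants: **12**; **13** prop-2-yn-1-ol; **14** trimethylaluminium
Product: **15** (2E,4Z,6S,7E,9E,11E,13E)-4-ethyl-2,6,8,10-tetramethyl-14-phenyltetradeca-2,4,7,9,11,13-hexaen-1-ol
Conditions: **13**, **14** (3 equiv), Cp2ZrCl2, ClCH2CH2Cl, rt; then **12**, ZnCl2, Pd(PPh3)4, THF, rt
Reagents that add atoms: **13**, C#CCO; **14**, C[Al](C)C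
Why: Negishi Zr-catalysed syn-carboalumination places methyl on the internal carbon to give the (E)-alkenylalane, and Pd/Zn cross-coupling proceeds with retention at both partners, giving the 2E,4Z diene.

**Step 10**
Reactants: **15**
Product: **16** (2E,4Z,6S,7E,9E,11E,13E)-4-ethyl-2,6,8,10-tetramethyl-14-phenyltetradeca-2,4,7,9,11,13-hexaenal
Conditions: activated MnO2, CH2Cl2, rt, dark
Reagents that add atoms: none
Why: Chemoselective neutral oxidation of the allylic alcohol; the 2E geometry rules out oxa-6π closure, and any cycloadduct already formed is carried forward.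

**Step 11**
Reactants: **16**
Product: **17** (1R,3aR,4R,5S,7aS)-3-ethyl-1,4,5,7-tetramethyl-5-[(1E,3E)-4-phenylbuta-1,3-dienyl]-3a,4,5,7a-tetrahydro-1H-indene-4-carbaldehyde
Conditions: PhMe, BHT (cat.), 80 °C, Ar, dark
Reagents that add atoms: none
Why: Intramolecular Diels–Alder reaction of the C7–C10 (E,E)-diene with the C2=C3 (E)-enal through the three-atom tether containing the 4Z alkene.
- The CHO-endo transition state gives the trans ring fusion.
- The diene and dienophile geometries fix C3a, C4, C5 and C7a relative to one another.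
- A(1,3) strain between the C8 methyl and C6 puts C6–H in the diene plane, so the dienophile adds anti to the C6 methyl; this relays the absolute configuration from C6 (C1 of the product).
- Any 4E isomer carried from step 8 cannot cyclise and is removed here.

**Step 12**
Reactants: **17**
Product: **18** 22-nor-zyggomphic acid B, (1R,3aR,4R,5S,7aS)-3-ethyl-1,4,5,7-tetramethyl-5-[(1E,3E)-4-phenylbuta-1,3-dienyl]-3a,4,5,7a-tetrahydro-1H-indene-4-carboxylic acid
Conditions: NaClO2, NaH2PO4, 2-methyl-2-butene (excess), t-BuOH/H2O, 0 °C to rt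
Reagents that add atoms: sodium chlorite, [Na+].[O-]Cl=O
Why: Pinnick oxidation works on the hindered aldehyde, which has no epimerisable α-hydrogen, and the scavenger protects the alkenes from HOCl.

## Compound list

1 | methyl (R)-3-hydroxy-2-methylpropanoate | COC(=O)[C@H](C)CO | starting material
2 | methyl (R)-3-(TBS-oxy)-2-methylpropanoate | COC(=O)[C@H](C)CO[Si](C)(C)C(C)(C)C | intermediate
3 | (R)-3-(TBS-oxy)-2-methylpropanal | O=C[C@H](C)CO[Si](C)(C)C(C)(C)C | intermediate
4 | 2-(triphenylphosphoranylidene)propanal | CC(C=O)=P(c1ccccc1)(c1ccccc1)c1ccccc1 | starting material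
5 | (S,E)-5-(TBS-oxy)-2,4-dimethylpent-2-enal | O=C/C(C)=C/[C@H](C)CO[Si](C)(C)C(C)(C)C | intermediate
6 | (S,2E,4E)-7-(TBS-oxy)-2,4,6-trimethylhepta-2,4-dienal | O=C/C(C)=C/C(C)=C/[C@H](C)CO[Si](C)(C)C(C)(C)C | intermediate
7 | diethyl cinnamylphosphonate | CCOP(=O)(OCC)C/C=C/c1ccccc1 | starting material
8 | TBS ether of (2S,3E,5E,7E,9E)-2,4,6-trimethyl-10-phenyldeca-3,5,7,9-tetraen-1-ol | CC(C)(C)[Si](C)(C)OC[C@@H](C)/C=C(C)/C=C(C)/C=C/C=C/c1ccccc1 | intermediate
9 | (2S,3E,5E,7E,9E)-2,4,6-trimethyl-10-phenyldeca-3,5,7,9-tetraen-1-ol | OC[C@@H](C)/C=C(C)/C=C(C)/C=C/C=C/c1ccccc1 | intermediate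
10 | (2S,3E,5E,7E,9E)-2,4,6-trimethyl-10-phenyldeca-3,5,7,9-tetraenal | O=C[C@@H](C)/C=C(C)/C=C(C)/C=C/C=C/c1ccccc1 | intermediate
11 | propyltriphenylphosphonium bromide | CCC[P+](c1ccccc1)(c1ccccc1)c1ccccc1.[Br-] | starting material
12 | [(1E,3E,5E,7E,9S,10Z)-11-iodo-5,7,9-trimethyltrideca-1,3,5,7,10-pentaenyl]benzene | CC/C(I)=C/[C@@H](C)/C=C(C)/C=C(C)/C=C/C=C/c1ccccc1 | intermediate
13 | prop-2-yn-1-ol | C#CCO | starting material
14 | trimethylaluminium | C[Al](C)C | starting material
15 | (2E,4Z,6S,7E,9E,11E,13E)-4-ethyl-2,6,8,10-tetramethyl-14-phenyltetradeca-2,4,7,9,11,13-hexaen-1-ol | OC/C(C)=C/C(CC)=C\[C@@H](C)/C=C(C)/C=C(C)/C=C/C=C/c1ccccc1 | intermediate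
16 | (2E,4Z,6S,7E,9E,11E,13E)-4-ethyl-2,6,8,10-tetramethyl-14-phenyltetradeca-2,4,7,9,11,13-hexaenal | O=C/C(C)=C/C(CC)=C\[C@@H](C)/C=C(C)/C=C(C)/C=C/C=C/c1ccccc1 | intermediate
17 | (1R,3aR,4R,5S,7aS)-3-ethyl-1,4,5,7-tetramethyl-5-[(1E,3E)-4-phenylbuta-1,3-dienyl]-3a,4,5,7a-tetrahydro-1H-indene-4-carbaldehyde | CCC1=C[C@@H](C)[C@@H]2C(C)=C[C@](C)(/C=C/C=C/c3ccccc3)[C@](C)(C=O)[C@@H]12 | intermediate
18 | 22-nor-zyggomphic acid B | CCC1=C[C@@H](C)[C@@H]2C(C)=C[C@](C)(/C=C/C=C/c3ccccc3)[C@](C)(C(=O)O)[C@@H]12 | target

## Summary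

Total steps: 12. Longest linear sequence: 12 (fully linear from **1**; steps 10 and 11 can be telescoped).

Steps most likely to fail:

1. **Step 8 (with step 7).** Aldehyde **10** is α-methyl and β,γ-unsaturated into a phenyl-tetraene, so it may epimerise or conjugate, and Zhao olefinations give only moderate Z-selectivity and yield. Fallback: reverse the order of chain building. Do the Stork–Zhao reaction first on the robust Roche aldehyde from (S)-Roche ester to give TBSOCH2CH(Me)CH=C(I)Et, then desilylate, oxidise and build the tetraene with the room-temperature ylide Ph3P=C(Me)CO2Et followed by DIBAL and MnO2 cycles, and couple the iodide last.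

2. **Step 9.** The one-pot alane coupling onto a hindered (Z)-iodide may suffer competing methyl transfer, low conversion or Z/E erosion. Fallback: Stille coupling of **12** with a preformed β-stannyl methacrylate, ethyl (E)-2-methyl-3-(tributylstannyl)acrylate (not a catalogue reagent; it would need to be prepared, for example from the (E)-3-iodo-2-methylacrylate). This gives the hexaenoate; LiOH then gives the hexaenoic acid, which is cyclised directly, so steps 10 and 12 are no longer needed.

3. **Step 11.** The IMDA forms two adjacent quaternary carbons, and endo/exo or facial selectivity, a [1,5]-H shift of the (Z)-diene, or polymerisation could intervene. Fallback: oxidise acyclic **16** to the hexaenoic acid first (Pinnick) and cyclise the free acid or its carboxylate in aqueous medium, or as a Lewis-acid-activated acyl derivative at low temperature.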